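The numbers in the tables were generated by integration from invented constants.

Take the logarithm of one ratio and let it carry the flask.

| flask | left-handed substrate | right-handed substrate | coupling partner | temperature | remark | time |
|---|---|---|---|---|---|---|
| Sunday's | 0.70 M | 0.70 M | 1.1 M | −1 °C | run made earlier |  |
| Friday's | 1.1 M | 1.1 M | 1.1 M | 40 °C | run made earlier |  |
| spring | 0.50 M | 0.50 M | 1.10 M | 5 °C |  | 3.0 min |
| noon | 0.50 M | 0.50 M | 1.10 M | −20 °C |  | 3.0 min |
| midnight | 0.50 M | 0.50 M | 1.10 M | 55 °C |  | 3.0 min |
| dusk | 0.50 M | 0.50 M | 1.10 M | 30 °C |  | 3.0 min |

- Sunday's (time / s: left-handed product / %, right-handed product / %): 20.0: 2.1, 0.8; 40.0: 4.4, 1.5; 60.0: 6.0, 3.2; 80.0: 7.9, 3.5; 120: 10.0, 4.4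
- Friday's (time / s: left-handed product / %, right-handed product / %): 10.0: 7.6, 10.3; 20.0: 9.9, 12.4

(scatter of a reading: 0.3 percentage points)

- coupling partner is single-handed; left-handed substrate and right-handed substrate are mirror images of each other, charged as a racemate, each of them at the stated concentration
- an excess is the difference of the two amounts in percent of their sum
- an excess is below zero if the other one leads
- the handed part of coupling partner does not stay in what it makes, so the products of the two hands are mirror images too

* the best flask by excess of left-handed product over right-handed product; "all alike" if 1.5 percentage points covers them all (spring / noon / midnight / dusk / all alike)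
* excess of left-handed product over right-handed product at the end, spring
* excess of left-handed product over right-handed product at the end, noon
* excess of left-handed product over right-handed product at the end, midnight
* excess of left-handed product over right-handed product at the end, dusk

Start with the first instants. Both substrates stand equal and meet the same coupling partner. Take each coupling as first order in each reactant: c(coupling partner) then cancels, and left-handed product over right-handed product is s, the selectivity factor. The excess is (s−1)/(s+1).

Read s from the last reading of each run. Sunday's gives 2.27 at −1 °C, and Friday's gives 0.798 at 40 °C. Their decimal logarithms are 0.356 and −0.0980, so the lead changes hands between these runs; their charges differ too, but with the two substrates equal in each run the charge cancels from the first ratio. Assume the logarithm runs straight in reciprocal temperature. The two runs then give 18.1 kJ mol⁻¹ for the selectivity gap, the excess of the right-handed coupling's activation energy over the left-handed coupling's.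

Now the middle of a run. By its last reading, Sunday's run had turned 20.0% of the left-handed substrate into product and 8.80% of the right-handed, more of the left. In Sunday's run the left-handed substrate thinned faster, so expect spring, warmer and longer than that run, to end below its reckoned excess.

Then the end. Friday's run made 17.9% in its first 10.0 s and less, 4.40%, in the next 10.0 s. Its couplings had used 0.491 M, less than the 1.1 M of coupling partner charged, so I take the slowing to mean that coupling partner leaves by a route these readings don't show. Expect midnight, hotter than Friday's run, to stop early and keep its early excess.

My reckoning carries s from Sunday's along the gap: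

- Noon: s = 4.14, excess 61.1%.
- Spring: excess 31.3%, before thinning.
- Dusk: excess 0.195%.
- Midnight: excess −26.5%.

Noon leads, higher than the others.

The forecast, whose figures differ from mine, names noon with 65% (48% to 78%), spring 30% (20% to 38%), dusk 0% (−9% to 9%) and midnight −28% (−42% to −14%): “Selectivity therefore inverts with temperature.”

The flask gives noon as best: noon 62.3%, spring 27.5%, dusk −3.27%, midnight −31.0%.

    2 coupling partner → self-condensation product (k = 0.00350 M⁻¹ s⁻¹, Ea = 67.0 kJ mol⁻¹)
    right-handed substrate ⇌ achiral form (K = 0.570, k = 0.00380 s⁻¹, Ea = 75.0 kJ mol⁻¹, ΔH = −47.0 kJ mol⁻¹)
    left-handed substrate ⇌ achiral form (K = 0.570, k = 0.00380 s⁻¹, Ea = 75.0 kJ mol⁻¹, ΔH = −47.0 kJ mol⁻¹)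
    coupling partner + left-handed substrate → left-handed product (k = 0.00380 M⁻¹ s⁻¹, Ea = 47.0 kJ mol⁻¹)
    coupling partner + right-handed substrate → right-handed product (k = 0.00200 M⁻¹ s⁻¹, Ea = 67.0 kJ mol⁻¹)
    (constants at 5 °C)

Noon's excess means s = 4.31 against the reckoned 4.14. That flask held 2.65% achiral form and 0.0384 M self-condensation product at the end, with 88% of the left-handed substrate and 95% of the right-handed left. Carry the gap to the neighbour, a flask like noon kept at −5 °C: s = 2.56, excess 43.8%. That flask ended with 10.8% left-handed product, 4.46% right-handed product and an excess of 41.7%.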